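**Plan**

- Numbering: ring A is the central benzene. C1 carries the methide carbon C7, C2 carries ring D (2,4-dihydroxyphenyl), C3 and C4 carry H, C5 carries CH2OH, and C6 carries the alkyne C8≡C9 to ring E. Rings B and C are the two para-oxygenated aryl groups on C7.
- Enabling feature: C2–C3–C4–C5 of ring A is a diene unit with hydrogen on its inner carbons C3 and C4. C1–C6 is what remains of a triple bond conjugated to the C7 carbonyl on one side and to C8≡C9 on the other. Ring A is therefore a dehydrogenated diene-plus-ynone cycloadduct.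
- Cuts, in retrosynthetic order: C7=ring C (quinone methide back to carbinol, then the C7–aryl bond back to a ketone); C1–C2 and C5–C6 of ring A (Diels–Alder); the C4=C5 alkene of the diene (vinylogous HWE); the C(sp)–aryl and C(sp)–C7 bonds of the diynone.
- Forward order: rings D, B and E are carried on two open-chain partners (aryl diene and diynone). Ring A closes between them and is aromatised in the same flask. Ring C is added to the C7 ketone, and acid then removes all protecting groups and unveils the quinone methide.
- Stereochemistry: the target has no stereocentre and no stereogenic double bond, because rings B and C are the same aryl group. The E,E geometry of the diene comes from the HWE step, and the two sp3 centres of the cycloadduct are erased on aromatisation.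

Key step: step 10

Assumption: the target is taken in the open quinone methide form drawn; the ortho phenol of ring D is assumed not to remain added to C7 after neutral work-up.

**Route**

Step 1
Reactants: 1 2,4-dihydroxybenzaldehyde
Product: 2 2,4-bis(methoxymethoxy)benzaldehyde
Conditions: MOMCl (3 equiv), i-Pr2NEt, CH2Cl2, 0 °C to 40 °C
Reagents that add atoms: chloromethyl methyl ether (MOMCl), COCCl
Why: Base-mediated O-alkylation of both phenols (MOM ether formation), in which excess reagent and gentle warming overcome the hydrogen bond that ties the ortho phenol to the aldehyde.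

Step 2
Reactants: 2 2,4-bis(methoxymethoxy)benzaldehyde; 3 triethyl 4-phosphonocrotonate
Product: 4 ethyl (2E,4E)-5-[2,4-bis(methoxymethoxy)phenyl]penta-2,4-dienoate
Conditions: LiN(SiMe3)2, THF, −78 °C to rt
Reagents that add atoms: none
Why: Vinylogous Horner–Wadsworth–Emmons olefination, in which the delocalised phosphonate anion attacks the non-enolisable aryl aldehyde through its phosphorus-bearing carbon and reversible addition–elimination gives the new conjugated alkene E while the existing C2=C3 bond stays E.

Step 3
Reactants: 4 ethyl (2E,4E)-5-[2,4-bis(methoxymethoxy)phenyl]penta-2,4-dienoate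
Product: 5 (2E,4E)-5-[2,4-bis(methoxymethoxy)phenyl]penta-2,4-dien-1-ol
Conditions: i-Bu2AlH (2.2 equiv), CH2Cl2, −78 °C; aq. potassium sodium tartrate work-up
Reagents that add atoms: none
Why: Hydride 1,2-reduction of the conjugated ester to the allylic alcohol with i-Bu2AlH at low temperature, which leaves the diene geometry and the acetals untouched.

Step 4
Reactants: 5 (2E,4E)-5-[2,4-bis(methoxymethoxy)phenyl]penta-2,4-dien-1-ol
Product: 6 tert-butyl{[(2E,4E)-5-[2,4-bis(methoxymethoxy)phenyl]penta-2,4-dien-1-yl]oxy}dimethylsilane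
Conditions: TBSCl, imidazole, DMF, 0 °C to rt
Reagents that add atoms: tert-butyldimethylsilyl chloride (TBSCl), CC(C)(C)[Si](C)(C)Cl
Why: Imidazole-promoted silylation of the primary allylic alcohol under basic conditions, which avoids ionisation of the acid-sensitive dienyl carbinol.

Step 5
Reactants: 7 4-hydroxybenzaldehyde
Product: 8 4-(methoxymethoxy)benzaldehyde
Conditions: MOMCl, i-Pr2NEt, CH2Cl2, 0 °C to rt
Reagents that add atoms: chloromethyl methyl ether (MOMCl), COCCl
Why: Straightforward MOM ether formation at an acidic, unhindered phenol.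

Step 6
Reactants: 9 1,4-bis(trimethylsilyl)buta-1,3-diyne; 8 4-(methoxymethoxy)benzaldehyde
Product: 11 1-[4-(methoxymethoxy)phenyl]-5-(trimethylsilyl)penta-2,4-diyn-1-ol (racemic), via lithium 4-(trimethylsilyl)buta-1,3-diynide 10 (not isolated)
Conditions: MeLi·LiBr (1.0 equiv), THF, rt; then 8, −78 °C to 0 °C; aq. NH4Cl
Reagents that add atoms: none
Why: MeLi·LiBr cleaves one C(sp)–Si bond of the bis-silyl diyne selectively and the resulting lithium acetylide undergoes 1,2-addition to the non-enolisable aldehyde; the carbinol centre is formed racemic and is removed by the oxidation in step 9.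

Step 7
Reactants: 12 4-iodophenol
Product: 13 1-iodo-4-(methoxymethoxy)benzene
Conditions: MOMCl, i-Pr2NEt, CH2Cl2, 0 °C to rt
Reagents that add atoms: chloromethyl methyl ether (MOMCl), COCCl
Why: MOM ether formation at a simple phenol, with the aryl iodide inert to the conditions.

Step 8
Reactants: 11 1-[4-(methoxymethoxy)phenyl]-5-(trimethylsilyl)penta-2,4-diyn-1-ol; 13 1-iodo-4-(methoxymethoxy)benzene
Product: 15 1,5-bis[4-(methoxymethoxy)phenyl]penta-2,4-diyn-1-ol (racemic), via terminal diynol 14 (not isolated)
Conditions: Pd(PPh3)4 (5 mol %), CuI (10 mol %), K2CO3, MeOH/THF (degassed), rt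
Reagents that add atoms: none
Why: Sonogashira coupling with in situ protodesilylation, in which methanolic carbonate releases the terminal diyne slowly so that it is taken up by copper and coupled with the aryl iodide (fast oxidative addition to zerovalent palladium) before it can accumulate.

Step 9
Reactants: 15 1,5-bis[4-(methoxymethoxy)phenyl]penta-2,4-diyn-1-ol
Product: 16 1,5-bis[4-(methoxymethoxy)phenyl]penta-2,4-diyn-1-one
Conditions: MnO2 (activated, excess), CH2Cl2, rt
Reagents that add atoms: none
Why: MnO2 oxidation of a secondary alcohol that is both benzylic and propargylic, under neutral conditions that spare the acetals and the sensitive cross-conjugated diynone.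

Step 10
Reactants: 6 tert-butyl{[(2E,4E)-5-[2,4-bis(methoxymethoxy)phenyl]penta-2,4-dien-1-yl]oxy}dimethylsilane; 16 1,5-bis[4-(methoxymethoxy)phenyl]penta-2,4-diyn-1-one
Product: 18 {4-({[tert-butyl(dimethyl)silyl]oxy}methyl)-2',4'-bis(methoxymethoxy)-3-{[4-(methoxymethoxy)phenyl]ethynyl}biphenyl-2-yl}[4-(methoxymethoxy)phenyl]methanone, via cis-cyclohexa-1,4-diene adduct 17 (not isolated)
Conditions: toluene, 120 °C, sealed tube, BHT (trace); cool to rt, then DDQ (1.2 equiv), rt
Reagents that add atoms: none
Why: Concerted but asynchronous normal-electron-demand [4+2] cycloaddition in which the HOMO of the s-cis (E,E)-diene 6, raised by the 2,4-dialkoxyphenyl group, overlaps with the LUMO of the carbonyl-conjugated triple bond of 16; the closest known reaction type is the thermal Diels–Alder reaction of 1-aryl-1,3-dienes with alkynyl ketones followed by DDQ dehydrogenation of the cyclohexa-1,4-diene. Ring A closes by this intermolecular cycloaddition, which makes C5–C6 and C1–C2 in one event from two open-chain partners (six-membered carbocycle, no tether). The two sp3 centres of adduct 17 (C2 and C5, cis by suprafacial addition to the E,E-diene) are transient and disappear when DDQ abstracts hydride from the doubly allylic positions, so no stereocentre has to be controlled. Regioselectivity is required and comes from pairing the largest diene HOMO coefficient (C5, the terminus remote from the aryl group) with the largest dienophile LUMO coefficient (C6, β to the carbonyl), which places ring D beside the aroyl group and CH2OTBS beside the alkyne. Chemoselectivity for the ynone triple bond over C8≡C9 follows from the same polarisation, because only the former is directly activated by the carbonyl, and the aromatised product is no longer a dienophile. The MOM acetals, the silyl ether and the remaining alkyne are inert to DDQ at room temperature.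

Step 11
Reactants: 18 {4-({[tert-butyl(dimethyl)silyl]oxy}methyl)-2',4'-bis(methoxymethoxy)-3-{[4-(methoxymethoxy)phenyl]ethynyl}biphenyl-2-yl}[4-(methoxymethoxy)phenyl]methanone; 13 1-iodo-4-(methoxymethoxy)benzene
Product: 20 {4-({[tert-butyl(dimethyl)silyl]oxy}methyl)-2',4'-bis(methoxymethoxy)-3-{[4-(methoxymethoxy)phenyl]ethynyl}biphenyl-2-yl}bis[4-(methoxymethoxy)phenyl]methanol, via 4-(methoxymethoxy)phenyllithium 19 (not isolated)
Conditions: 13 (2 equiv), n-BuLi, THF, −78 °C; then 18, −78 °C to −40 °C; aq. NH4Cl at −40 °C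
Reagents that add atoms: none
Why: Iodine–lithium exchange followed by 1,2-addition of the aryllithium to a non-enolisable diaryl ketone, where the slim alkynyl group on one flank leaves an approach open and the cold quench keeps the alkoxide from adding to the neighbouring alkyne.

Step 12
Reactants: 20 {4-({[tert-butyl(dimethyl)silyl]oxy}methyl)-2',4'-bis(methoxymethoxy)-3-{[4-(methoxymethoxy)phenyl]ethynyl}biphenyl-2-yl}bis[4-(methoxymethoxy)phenyl]methanol
Product: 22 selaginellin F, via hexahydroxy triarylmethanol 21 (not isolated)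
Conditions: HCl (3 M aq.), MeOH/THF, rt to 40 °C; then aq. NaHCO3 to pH 6–7
Reagents that add atoms: none
Why: Acidic methanolysis cleaves the four aryl MOM acetals and the silyl ether, and the tertiary carbinol, stabilised by two para-oxygenated aryl groups, ionises (SN1) and on neutralisation loses a phenolic proton to give the quinone methide (fuchsone formation), without geometric isomers because rings B and C are the same aryl group.

**Compound list**

1 | 2,4-dihydroxybenzaldehyde | O=Cc1ccc(O)cc1O | starting material
2 | 2,4-bis(methoxymethoxy)benzaldehyde | COCOc1ccc(C=O)c(OCOC)c1 | intermediate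
3 | triethyl 4-phosphonocrotonate, ethyl (2E)-4-(diethoxyphosphoryl)but-2-enoate | CCOC(=O)/C=C/CP(=O)(OCC)OCC | starting material
4 | ethyl (2E,4E)-5-[2,4-bis(methoxymethoxy)phenyl]penta-2,4-dienoate | CCOC(=O)/C=C/C=C/c1ccc(OCOC)cc1OCOC | intermediate
5 | (2E,4E)-5-[2,4-bis(methoxymethoxy)phenyl]penta-2,4-dien-1-ol | OC/C=C/C=C/c1ccc(OCOC)cc1OCOC | intermediate
6 | tert-butyl{[(2E,4E)-5-[2,4-bis(methoxymethoxy)phenyl]penta-2,4-dien-1-yl]oxy}dimethylsilane (diene for the key step) | CC(C)(C)[Si](C)(C)OC/C=C/C=C/c1ccc(OCOC)cc1OCOC | intermediate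
7 | 4-hydroxybenzaldehyde | O=Cc1ccc(O)cc1 | starting material
8 | 4-(methoxymethoxy)benzaldehyde | COCOc1ccc(C=O)cc1 | intermediate
9 | 1,4-bis(trimethylsilyl)buta-1,3-diyne | C[Si](C)(C)C#CC#C[Si](C)(C)C | starting material
10 | lithium 4-(trimethylsilyl)buta-1,3-diynide (not isolated) | [Li]C#CC#C[Si](C)(C)C | intermediate
11 | 1-[4-(methoxymethoxy)phenyl]-5-(trimethylsilyl)penta-2,4-diyn-1-ol (racemic) | C[Si](C)(C)C#CC#CC(O)c1ccc(OCOC)cc1 | intermediate
12 | 4-iodophenol | Oc1ccc(I)cc1 | starting material
13 | 1-iodo-4-(methoxymethoxy)benzene | COCOc1ccc(I)cc1 | intermediate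
14 | 1-[4-(methoxymethoxy)phenyl]penta-2,4-diyn-1-ol (racemic, not isolated) | C#CC#CC(O)c1ccc(OCOC)cc1 | intermediate
15 | 1,5-bis[4-(methoxymethoxy)phenyl]penta-2,4-diyn-1-ol (racemic) | COCOc1ccc(cc1)C#CC#CC(O)c1ccc(OCOC)cc1 | intermediate
16 | 1,5-bis[4-(methoxymethoxy)phenyl]penta-2,4-diyn-1-one (dienophile for the key step) | O=C(C#CC#Cc1ccc(OCOC)cc1)c1ccc(OCOC)cc1 | intermediate
17 | {6-[2,4-bis(methoxymethoxy)phenyl]-3-({[tert-butyl(dimethyl)silyl]oxy}methyl)-2-{[4-(methoxymethoxy)phenyl]ethynyl}cyclohexa-1,4-dien-1-yl}[4-(methoxymethoxy)phenyl]methanone (3,6-cis, racemic, one enantiomer drawn, not isolated) | O=C(c1ccc(OCOC)cc1)C1=C(C#Cc2ccc(OCOC)cc2)[C@H](CO[Si](C)(C)C(C)(C)C)C=C[C@@H]1c1ccc(OCOC)cc1OCOC | intermediate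
18 | {4-({[tert-butyl(dimethyl)silyl]oxy}methyl)-2',4'-bis(methoxymethoxy)-3-{[4-(methoxymethoxy)phenyl]ethynyl}biphenyl-2-yl}[4-(methoxymethoxy)phenyl]methanone (ring A complete) | O=C(c1ccc(OCOC)cc1)c1c(-c2ccc(OCOC)cc2OCOC)ccc(CO[Si](C)(C)C(C)(C)C)c1C#Cc1ccc(OCOC)cc1 | intermediate
19 | 4-(methoxymethoxy)phenyllithium (not isolated) | [Li]c1ccc(OCOC)cc1 | intermediate
20 | {4-({[tert-butyl(dimethyl)silyl]oxy}methyl)-2',4'-bis(methoxymethoxy)-3-{[4-(methoxymethoxy)phenyl]ethynyl}biphenyl-2-yl}bis[4-(methoxymethoxy)phenyl]methanol | OC(c1ccc(OCOC)cc1)(c1ccc(OCOC)cc1)c1c(-c2ccc(OCOC)cc2OCOC)ccc(CO[Si](C)(C)C(C)(C)C)c1C#Cc1ccc(OCOC)cc1 | intermediate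
21 | {2',4'-dihydroxy-4-(hydroxymethyl)-3-[(4-hydroxyphenyl)ethynyl]biphenyl-2-yl}bis(4-hydroxyphenyl)methanol (present in acid as its carbenium ion, not isolated) | OCc1ccc(-c2ccc(O)cc2O)c(C(O)(c2ccc(O)cc2)c2ccc(O)cc2)c1C#Cc1ccc(O)cc1 | intermediate
22 | selaginellin F, 4-[{2',4'-dihydroxy-4-(hydroxymethyl)-3-[(4-hydroxyphenyl)ethynyl]biphenyl-2-yl}(4-hydroxyphenyl)methylidene]cyclohexa-2,5-dien-1-one | O=C1C=CC(=C(c2ccc(O)cc2)c2c(-c3ccc(O)cc3O)ccc(CO)c2C#Cc2ccc(O)cc2)C=C1 | target

**Summary**

Total step count: 12.
Longest linear sequence: 7 steps (1 → 2 → 4 → 5 → 6 → 18 → 20 → 22, or equally 7 → 8 → 11 → 15 → 16 → 18 → 20 → 22).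

**Steps most likely to fail**

Step 10. The cycloaddition of the 1,4-disubstituted diene with the hindered aryl ynone may be sluggish, so that thermal oligomerisation of the diynone competes and the regiochemical preference erodes at the temperature needed. The fallback keeps the same two ring-forming bonds but moves the dienophile to the aldehyde oxidation level, which is smaller and more electron-poor. It sets out from lithium diynide 10 (generated from 9 as in step 6), iodide 13 and diene 6, and returns at ketone 18. Trapping 10 with paraformaldehyde should give 5-(trimethylsilyl)penta-2,4-diyn-1-ol F1. Desilylation in the coupling flask (K2CO3, MeOH) to penta-2,4-diyn-1-ol F2 and Sonogashira coupling with 13 [Pd(PPh3)4, CuI] should give 5-[4-(methoxymethoxy)phenyl]penta-2,4-diyn-1-ol F3, and MnO2 should oxidise it to 5-[4-(methoxymethoxy)phenyl]penta-2,4-diynal F4. Diels–Alder reaction of this ynal with 6 is expected at lower temperature and with the same orientation, giving the cis-cyclohexa-1,4-diene carbaldehyde F5, which DDQ should dehydrogenate to the biaryl benzaldehyde F6. Addition of aryllithium 19 should give the diarylmethanol F7, and MnO2 oxidation of this benzylic alcohol returns ketone 18.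

Step 12. Under protic acid the freed CH2OH or methanol may add across the neighbouring electron-rich arylalkyne, the benzylic alcohol may be etherified, or the hindered acetals on ring D may be cleaved incompletely. The ring D ortho phenol may also add reversibly to C7. The fallback separates the two deprotections and keeps the primary alcohol silylated while a Lewis acid is present. It sets out from carbinol 20 and returns at target 22. Me3SiOTf with 2,2'-bipyridyl in CH2Cl2 at 0 °C, followed by water, should cleave the four aryl MOM ethers through aryl silyl ethers and ionise the carbinol, so that aqueous work-up gives the silyl-protected quinone methide O-TBS-selaginellin F F8. HF·pyridine in THF at 0 °C should then remove the silyl ether to give 22.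

Step 8. The terminal diyne released in the flask may undergo oxidative homocoupling or oligomerisation faster than cross-coupling. The fallback attaches ring E before the carbinol is made, so that no terminal diyne is formed at any point. It sets out from lithium diynide 10, iodide 13 and aldehyde 8, and returns at carbinol 15. Transmetalation of 10 with ZnBr2 should give [4-(trimethylsilyl)buta-1,3-diynyl]zinc bromide F9. Negishi coupling with 13 [Pd(PPh3)4, THF, rt] should give 1-(methoxymethoxy)-4-[4-(trimethylsilyl)buta-1,3-diynyl]benzene F10. MeLi·LiBr should convert this into lithium 4-[4-(methoxymethoxy)phenyl]buta-1,3-diynide F11, which adds to aldehyde 8 at −78 °C to give 15.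

**Further compounds**

F1 | step 10 | 5-(trimethylsilyl)penta-2,4-diyn-1-ol | OCC#CC#C[Si](C)(C)C
F2 | step 10 | penta-2,4-diyn-1-ol (formed in the flask) | OCC#CC#C
F3 | step 10 | 5-[4-(methoxymethoxy)phenyl]penta-2,4-diyn-1-ol | OCC#CC#Cc1ccc(OCOC)cc1
F4 | step 10 | 5-[4-(methoxymethoxy)phenyl]penta-2,4-diynal | O=CC#CC#Cc1ccc(OCOC)cc1
F5 | step 10 | 6-[2,4-bis(methoxymethoxy)phenyl]-3-({[tert-butyl(dimethyl)silyl]oxy}methyl)-2-{[4-(methoxymethoxy)phenyl]ethynyl}cyclohexa-1,4-diene-1-carbaldehyde (3,6-cis, racemic, one enantiomer drawn) | O=CC1=C(C#Cc2ccc(OCOC)cc2)[C@H](CO[Si](C)(C)C(C)(C)C)C=C[C@@H]1c1ccc(OCOC)cc1OCOC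
F6 | step 10 | 4-({[tert-butyl(dimethyl)silyl]oxy}methyl)-2',4'-bis(methoxymethoxy)-3-{[4-(methoxymethoxy)phenyl]ethynyl}biphenyl-2-carbaldehyde | O=Cc1c(-c2ccc(OCOC)cc2OCOC)ccc(CO[Si](C)(C)C(C)(C)C)c1C#Cc1ccc(OCOC)cc1
F7 | step 10 | {4-({[tert-butyl(dimethyl)silyl]oxy}methyl)-2',4'-bis(methoxymethoxy)-3-{[4-(methoxymethoxy)phenyl]ethynyl}biphenyl-2-yl}[4-(methoxymethoxy)phenyl]methanol (racemic) | OC(c1ccc(OCOC)cc1)c1c(-c2ccc(OCOC)cc2OCOC)ccc(CO[Si](C)(C)C(C)(C)C)c1C#Cc1ccc(OCOC)cc1
F8 | step 12 | O-TBS-selaginellin F, 4-[{4-({[tert-butyl(dimethyl)silyl]oxy}methyl)-2',4'-dihydroxy-3-[(4-hydroxyphenyl)ethynyl]biphenyl-2-yl}(4-hydroxyphenyl)methylidene]cyclohexa-2,5-dien-1-one | O=C1C=CC(=C(c2ccc(O)cc2)c2c(-c3ccc(O)cc3O)ccc(CO[Si](C)(C)C(C)(C)C)c2C#Cc2ccc(O)cc2)C=C1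
F9 | step 8 | [4-(trimethylsilyl)buta-1,3-diynyl]zinc bromide | Br[Zn]C#CC#C[Si](C)(C)C
F10 | step 8 | 1-(methoxymethoxy)-4-[4-(trimethylsilyl)buta-1,3-diynyl]benzene | COCOc1ccc(C#CC#C[Si](C)(C)C)cc1
F11 | step 8 | lithium 4-[4-(methoxymethoxy)phenyl]buta-1,3-diynide | [Li]C#CC#Cc1ccc(OCOC)cc1
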